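Numbering: ring C1 (CHOAc), C2 (CHOAng), C3 (CMeOH), C4 (CHOH), C5, C6; chain C7(=C14H2), C8 (CHOH), C9, C10 (CHOAng), C11. The exocyclic C7=C14 methylene is treated as a masked ketone, so the whole side chain becomes a chiral α'-silyloxy vinyl ketone, and ring carbons C1–C4, with cis oxygens at C1 and C4, become a 1,4-bis(silyloxy)-2-methylbutadiene. One Lewis-acid Diels–Alder reaction forms C4–C5 and C1–C6, closes the only ring, joins both fragments and sets C1, C4 and C6 all cis. Its precursors are E,E-diene 4 and enone 17, which already carries C8 and C10; a hydroxyl-directed dihydroxylation then completes the all-cis ring.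

Key step: step 12

Remark (assumption on the chemistry): in step 12 the (R)-proline-derived oxazaborolidinium ion is taken to be the enantiomer whose own facial preference for vinyl ketones coincides with the substrate bias; should a test run show the reverse pairing, the (S)-cation is used with nothing else changed.

Step 1
Reactants: 1 (E)-4-acetoxy-2-methylbut-2-enal
Product: 2 (E)-4-hydroxy-2-methylbut-2-enal
Conditions: K2CO3 (0.1 equiv), MeOH, 0 °C; filtration through silica
Reagents that add atoms: none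
Why: Base-catalysed transesterification of a primary allylic acetate is fast at 0 °C, and the E-enal, which cannot close to a lactol, should survive the short exposure.

Step 2
Reactants: 2 (E)-4-hydroxy-2-methylbut-2-enal
Product: 3 (E)-2-methyl-4-(triethylsilyloxy)but-2-enal
Conditions: TESCl, imidazole, CH2Cl2, 0 °C
Reagents that add atoms: chlorotriethylsilane, CC[Si](Cl)(CC)CC
Why: Routine silylation of a primary alcohol; the triethylsilyl group is chosen so that O1 can later be freed while TBS ethers stay.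

Step 3
Reactants: 3 (E)-2-methyl-4-(triethylsilyloxy)but-2-enal
Product: 4 (1E,3E)-1-(tert-butyldimethylsilyloxy)-2-methyl-4-(triethylsilyloxy)buta-1,3-diene
Conditions: TBSOTf (1.1 equiv), Et3N (1.5 equiv), Et2O, 0 °C to rt; filtration, bulb-to-bulb distillation, used at once
Reagents that add atoms: tert-butyldimethylsilyl triflate, CC(C)(C)[Si](C)(C)OS(=O)(=O)C(F)(F)F
Why: Soft enolisation to a silyl dienol ether (O-silylation of the aldehyde, loss of the only γ-proton); the s-trans enal gives the 1E enol ether and allylic 1,3-strain with the C2 methyl keeps the OTES group outside, so the reactive E,E-diene should dominate.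

Step 4
Reactants: 5 3-hydroxy-3-methylbutan-2-one
Product: 6 3-methyl-3-(triethylsilyloxy)butan-2-one
Conditions: TESOTf, 2,6-lutidine, CH2Cl2, −78 to 0 °C
Reagents that add atoms: triethylsilyl triflate, CC[Si](CC)(CC)OS(=O)(=O)C(F)(F)F
Why: Silyl triflate silylation of a tertiary alcohol; capping O11 leaves O8 as the only hydroxyl able to direct the later reduction.

Step 5
Reactants: 6 3-methyl-3-(triethylsilyloxy)butan-2-one
Product: 7 3-methyl-3-(triethylsilyloxy)-2-(trimethylsilyloxy)but-1-ene
Conditions: TMSOTf, Et3N, CH2Cl2, 0 °C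
Reagents that add atoms: trimethylsilyl triflate, C[Si](C)(C)OS(=O)(=O)C(F)(F)F
Why: Enol silane formation by soft enolisation; the ketone has a single enolisable side, so no regiochemical question arises.

Step 6
Reactants: 7 3-methyl-3-(triethylsilyloxy)-2-(trimethylsilyloxy)but-1-ene; 8 ethyl glyoxylate (freshly distilled)
Product: 10 ethyl (2R)-2-hydroxy-5-methyl-4-oxo-5-(triethylsilyloxy)hexanoate, via O-trimethylsilyl aldol 9 (not isolated)
Conditions: (R)-BINOL (10 mol %), TiCl2(Oi-Pr)2 (10 mol %), 4 Å molecular sieves, CH2Cl2, 0 °C; then 1 M HCl, THF, 0 °C, brief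
Reagents that add atoms: none
Why: Catalytic enantioselective Mukaiyama aldol addition of an enol silane to glyoxylate chelated on the BINOL–titanium Lewis acid; the (R)-ligand is the one that gives (R)-α-hydroxy esters from glyoxylates, which sets C8, and brief acid removes only the secondary O-TMS group.

Step 7
Reactants: 10 ethyl (2R)-2-hydroxy-5-methyl-4-oxo-5-(triethylsilyloxy)hexanoate
Product: 12 (3R,5R)-3-hydroxy-5-(2-hydroxypropan-2-yl)oxolan-2-one, via anti-diol ester 11 (not isolated)
Conditions: Me4NBH(OAc)3 (5 equiv), MeCN/AcOH (1:1), −30 °C; then 1 M aq. HCl, rt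
Reagents that add atoms: none
Why: Evans–Saksena reduction, in which the C8 hydroxyl binds boron and delivers hydride through a chair to give the 1,3-anti diol (C10 set as R); aqueous acid then removes the tertiary TES ether and closes the γ-lactone, the form a 2,4-dihydroxy ester adopts in any case.

Step 8
Reactants: 12 (3R,5R)-3-hydroxy-5-(2-hydroxypropan-2-yl)oxolan-2-one
Product: 13 (3R,5R)-3-(tert-butyldimethylsilyloxy)-5-(2-hydroxypropan-2-yl)oxolan-2-one
Conditions: TBSCl, imidazole, DMF, rt
Reagents that add atoms: tert-butyldimethylsilyl chloride, CC(C)(C)[Si](C)(C)Cl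
Why: Selective silylation of the secondary hydroxyl; the tertiary O11–H does not react with a silyl chloride under these conditions.

Step 9
Reactants: 13 (3R,5R)-3-(tert-butyldimethylsilyloxy)-5-(2-hydroxypropan-2-yl)oxolan-2-one
Product: 14 (2R,4R)-2-(tert-butyldimethylsilyloxy)-4,5-dihydroxy-N-methoxy-N,5-dimethylhexanamide
Conditions: MeNHOMe·HCl (3 equiv), AlMe3 (3 equiv), CH2Cl2, 0 °C to rt; aq. potassium sodium tartrate work-up; crude used at once
Reagents that add atoms: N,O-dimethylhydroxylamine hydrochloride, CNOC.Cl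
Why: Weinreb aminolysis of a lactone by the aluminium amide, which is not basic enough to epimerise C8; immediate use of the crude diol prevents relactonisation.

Step 10
Reactants: 14 (2R,4R)-2-(tert-butyldimethylsilyloxy)-4,5-dihydroxy-N-methoxy-N,5-dimethylhexanamide
Product: 15 (2R)-2-(tert-butyldimethylsilyloxy)-N-methoxy-N-methyl-3-[(4R)-2,2,5,5-tetramethyl-1,3-dioxolan-4-yl]propanamide
Conditions: 2-methoxypropene, PPTS (cat.), CH2Cl2, 0 °C
Reagents that add atoms: 2-methoxypropene, COC(C)=C
Why: Kinetic acetonide formation on the only 1,2-diol (O10/O11), faster than acid-induced return to the lactone.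

Step 11
Reactants: 15 (2R)-2-(tert-butyldimethylsilyloxy)-N-methoxy-N-methyl-3-[(4R)-2,2,5,5-tetramethyl-1,3-dioxolan-4-yl]propanamide; 16 vinylmagnesium bromide
Product: 17 (4R)-4-(tert-butyldimethylsilyloxy)-5-[(4R)-2,2,5,5-tetramethyl-1,3-dioxolan-4-yl]pent-1-en-3-one
Conditions: THF, −20 to 0 °C; inverse quench into cold 1 M HCl
Reagents that add atoms: none
Why: Weinreb ketone synthesis, in which the magnesium chelate prevents over-addition; the acidic inverse quench protonates the released amine before it can add to the enone.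

Step 12
Reactants: 4 (1E,3E)-1-(tert-butyldimethylsilyloxy)-2-methyl-4-(triethylsilyloxy)buta-1,3-diene (1.5 equiv); 17 (4R)-4-(tert-butyldimethylsilyloxy)-5-[(4R)-2,2,5,5-tetramethyl-1,3-dioxolan-4-yl]pent-1-en-3-one
Product: 18 (2R)-2-(tert-butyldimethylsilyloxy)-1-[(1S,2R,5R)-5-(tert-butyldimethylsilyloxy)-4-methyl-2-(triethylsilyloxy)cyclohex-3-en-1-yl]-3-[(4R)-2,2,5,5-tetramethyl-1,3-dioxolan-4-yl]propan-1-one (all-cis C1-OTES/C4-OTBS/C6-acyl)
Conditions: (R)-B-(o-tolyl)-diphenylprolinol oxazaborolidinium triflimide [from the oxazaborolidine and Tf2NH] (20 mol %), CH2Cl2, −78 °C; Et3N quench; Et3N-deactivated silica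
Reagents that add atoms: none
Why: Proposed new method: a concerted, asynchronous normal-demand [4+2] cycloaddition between the donor diene and the boron-bound s-cis enone, in which diene carbon C4 bonds to C5 ahead of C1 to C6; the closest known reactions are oxazaborolidinium-catalysed Diels–Alder additions of vinyl ketones to silyloxydienes and the additions of hydrogen-bond-chelated chiral α'-hydroxy vinyl ketones, whereas face control by a non-chelated α'-silyloxy stereocentre has not been shown. The cyclohexene ring is closed in this single intermolecular suprafacial [4π+2π] event, which forms C4–C5 and C1–C6 and joins chain and ring. Regiochemistry (C3 methyl para to the C6 acyl group) follows because only this orientation places the developing allyl cation with the methyl-bearing C3 and the OTES-bearing C1 at its ends, the two silyloxy donors otherwise cancelling. C1 and C4 come out cis from the E,E geometry of 4, and C6 comes out cis to both through endo placement of the complexed C7 carbonyl. The sense of C6 relative to C8 is the uncertain element: boron has one free site and a TBS ether does not chelate, so the C8–O bond should turn out of the enone plane away from the C7=O dipole with C9 near that plane, the silyloxy group then covers the C6 Si face and the diene adds to the Re face, which is the target configuration (labelled 6S while C7 is a carbonyl). The chiral cation is chosen to shield the same face, and −78 °C with an amine quench keeps the β-silyloxy ketone from eliminating.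

Step 13
Reactants: 18 Diels–Alder adduct (C7 ketone)
Product: 19 C7-methylene compound (18 with C7=O converted into C7=C14H2; C1-OTES, C4-OTBS, C8-OTBS, O10/O11 acetonide)
Conditions: Cp2TiMe2 (3 equiv), toluene, 70 °C, dark
Reagents that add atoms: dimethyltitanocene, [CH3-].[CH3-].[Ti+4].c1cc[cH-]c1.c1cc[cH-]c1
Why: Petasis methylenation through Cp2Ti=CH2 and an oxatitanacyclobutane is non-basic, so neither β-elimination of O1 nor epimerisation at C6 or C8 should occur; the C6 label changes from S to R only because C7 loses CIP priority.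

Step 14
Reactants: 19 C7-methylene compound
Product: 20 C1 allylic alcohol (19 with the triethylsilyl ether cleaved; C1-OH cis to C4-OTBS and to the C6 chain)
Conditions: PPTS (0.1 equiv), MeOH/CH2Cl2 (1:1), 0 °C
Reagents that add atoms: none
Why: Mild acid methanolysis removes the secondary allylic TES ether far faster than the TBS ethers or the acetonide.

Step 15
Reactants: 20 C1 allylic alcohol
Product: 22 all-cis C1/C2/C3 triol (C2-OH and C3-OH cis to C1-OH, C4-OTBS and the C6 chain), via osmate ester TMEDA complex 21 (not isolated)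
Conditions: OsO4 (1.05 equiv), TMEDA (1.1 equiv), CH2Cl2, −78 °C; then aq. Na2SO3, THF, 60 °C
Reagents that add atoms: osmium tetroxide, O=[Os](=O)(=O)=O
Why: Hydrogen-bond-directed syn-dihydroxylation, in which the OsO4·TMEDA complex accepts a hydrogen bond from the pseudoaxial C1 hydroxyl and delivers both oxygens to C2 and C3 on the face of O1 (setting both centres), the allylic relationship favouring the ring alkene over the only homoallylic, hindered C7=C14.

Step 16
Reactants: 22 all-cis triol
Product: 25 C1-acetate with free C2/C3/C10/C11 hydroxyls (O4/O8 bis-TBS ether), via cyclic orthoacetate 23 (not isolated), via C1-acetate acetonide 24 (not isolated)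
Conditions: MeC(OMe)3 (1.5 equiv), PPTS (cat.), CH2Cl2, rt; then AcOH/H2O (4:1), rt to 40 °C
Reagents that add atoms: trimethyl orthoacetate, COC(C)(OC)OC; water, O
Why: Cyclic orthoester formation on the cis-secondary C1,C2-diol and acid hydrolysis, which opens to the axial ester (O1 is axial in the chair that keeps the C6 chain equatorial) and frees the equatorial C2-OH; the same aqueous acid hydrolyses the acetonide while secondary TBS ethers persist.

Step 17
Reactants: 25 C1-acetate with free C2/C3/C10/C11 hydroxyls; 26 angelic acid (4 equiv)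
Product: 28 O2,O10-bis-angelate (O4/O8 bis-TBS ether), via angelic 2,4,6-trichlorobenzoic anhydride 27 (not isolated)
Conditions: 2,4,6-trichlorobenzoyl chloride, Et3N, toluene, rt; then 25, toluene, 70 °C, no DMAP
Reagents that add atoms: none
Why: Yamaguchi-type mixed-anhydride esterification acylates the two free secondary hydroxyls and leaves the tertiary C3-OH and C11-OH alone; omitting the nucleophilic pyridine catalyst avoids the conjugate adduct that turns angelate into tiglate.

Step 18
Reactants: 28 O2,O10-bis-angelate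
Product: 29 CNP0325091.1
Conditions: HF·pyridine, pyridine, THF, 0 °C to rt
Reagents that add atoms: none
Why: Buffered fluoride desilylation removes both secondary TBS ethers under weakly acidic conditions that should not move or cleave the three esters.

Compound list
1 | (E)-4-acetoxy-2-methylbut-2-enal | CC(=O)OC/C=C(C)/C=O | starting material
2 | (E)-4-hydroxy-2-methylbut-2-enal | OC/C=C(C)/C=O | intermediate
3 | (E)-2-methyl-4-(triethylsilyloxy)but-2-enal | CC[Si](CC)(CC)OC/C=C(C)/C=O | intermediate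
4 | (1E,3E)-1-(tert-butyldimethylsilyloxy)-2-methyl-4-(triethylsilyloxy)buta-1,3-diene | CC[Si](CC)(CC)O/C=C/C(C)=C/O[Si](C)(C)C(C)(C)C | intermediate
5 | 3-hydroxy-3-methylbutan-2-one | CC(=O)C(C)(C)O | starting material
6 | 3-methyl-3-(triethylsilyloxy)butan-2-one | CC(=O)C(C)(C)O[Si](CC)(CC)CC | intermediate
7 | 3-methyl-3-(triethylsilyloxy)-2-(trimethylsilyloxy)but-1-ene | C=C(O[Si](C)(C)C)C(C)(C)O[Si](CC)(CC)CC | intermediate
8 | ethyl glyoxylate | CCOC(=O)C=O | starting material
9 | ethyl (2R)-5-methyl-4-oxo-5-(triethylsilyloxy)-2-(trimethylsilyloxy)hexanoate | CCOC(=O)[C@H](O[Si](C)(C)C)CC(=O)C(C)(C)O[Si](CC)(CC)CC | intermediate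
10 | ethyl (2R)-2-hydroxy-5-methyl-4-oxo-5-(triethylsilyloxy)hexanoate | CCOC(=O)[C@H](O)CC(=O)C(C)(C)O[Si](CC)(CC)CC | intermediate
11 | ethyl (2R,4R)-2,4-dihydroxy-5-methyl-5-(triethylsilyloxy)hexanoate | CCOC(=O)[C@H](O)C[C@@H](O)C(C)(C)O[Si](CC)(CC)CC | intermediate
12 | (3R,5R)-3-hydroxy-5-(2-hydroxypropan-2-yl)oxolan-2-one | O=C1[C@H](O)C[C@H](C(C)(C)O)O1 | intermediate
13 | (3R,5R)-3-(tert-butyldimethylsilyloxy)-5-(2-hydroxypropan-2-yl)oxolan-2-one | O=C1[C@H](O[Si](C)(C)C(C)(C)C)C[C@H](C(C)(C)O)O1 | intermediate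
14 | (2R,4R)-2-(tert-butyldimethylsilyloxy)-4,5-dihydroxy-N-methoxy-N,5-dimethylhexanamide | CON(C)C(=O)[C@H](O[Si](C)(C)C(C)(C)C)C[C@@H](O)C(C)(C)O | intermediate
15 | (2R)-2-(tert-butyldimethylsilyloxy)-N-methoxy-N-methyl-3-[(4R)-2,2,5,5-tetramethyl-1,3-dioxolan-4-yl]propanamide | CON(C)C(=O)[C@H](O[Si](C)(C)C(C)(C)C)C[C@@H](OC(C)(C)O1)C1(C)C | intermediate
16 | vinylmagnesium bromide | C=C[Mg]Br | starting material
17 | (4R)-4-(tert-butyldimethylsilyloxy)-5-[(4R)-2,2,5,5-tetramethyl-1,3-dioxolan-4-yl]pent-1-en-3-one | C=CC(=O)[C@H](O[Si](C)(C)C(C)(C)C)C[C@@H](OC(C)(C)O1)C1(C)C | intermediate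
18 | Diels–Alder adduct: (2R)-2-(tert-butyldimethylsilyloxy)-1-[(1S,2R,5R)-5-(tert-butyldimethylsilyloxy)-4-methyl-2-(triethylsilyloxy)cyclohex-3-en-1-yl]-3-[(4R)-2,2,5,5-tetramethyl-1,3-dioxolan-4-yl]propan-1-one; C1-OTES, C4-OTBS and C6 acyl all cis | O=C([C@H](O[Si](C)(C)C(C)(C)C)C[C@@H](OC(C)(C)O1)C1(C)C)[C@H]2C[C@@H](O[Si](C)(C)C(C)(C)C)C(C)=C[C@H]2O[Si](CC)(CC)CC | intermediate
19 | C7-methylene compound: 18 with C7=O replaced by C7=C14H2, all stereocentres unchanged in space | C=C([C@H](O[Si](C)(C)C(C)(C)C)C[C@@H](OC(C)(C)O1)C1(C)C)[C@H]2C[C@@H](O[Si](C)(C)C(C)(C)C)C(C)=C[C@H]2O[Si](CC)(CC)CC | intermediate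
20 | C1 allylic alcohol: 19 with free C1-OH, cis to C4-OTBS and the C6 chain | C=C([C@H](O[Si](C)(C)C(C)(C)C)C[C@@H](OC(C)(C)O1)C1(C)C)[C@H]2C[C@@H](O[Si](C)(C)C(C)(C)C)C(C)=C[C@H]2O | intermediate
21 | cyclic C2,C3-osmate ester (hexavalent osmium, dioxo, TMEDA-bound) on the face of O1 | C=C([C@H](O[Si](C)(C)C(C)(C)C)C[C@@H](OC(C)(C)O1)C1(C)C)[C@H]2C[C@@H](O[Si](C)(C)C(C)(C)C)[C@@](C)(O[Os-2]3(=O)(=O)([N+](C)(C)CC[N+]3(C)C)O4)[C@@H]4[C@H]2O | intermediate
22 | all-cis triol: C1-OH, C2-OH, C3-OH, C4-OTBS and the C6 chain on one ring face, C3 methyl on the other; C7 methylene, C8-OTBS, O10/O11 acetonide | C=C([C@H](O[Si](C)(C)C(C)(C)C)C[C@@H](OC(C)(C)O1)C1(C)C)[C@H]2C[C@@H](O[Si](C)(C)C(C)(C)C)[C@@](C)(O)[C@@H](O)[C@H]2O | intermediate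
23 | cyclic C1,C2-orthoacetate of 22 (2-methoxy-2-methyl-1,3-dioxolane fused at C1–C2, orthoester carbon as a mixture) | C=C([C@H](O[Si](C)(C)C(C)(C)C)C[C@@H](OC(C)(C)O1)C1(C)C)[C@H]2C[C@@H](O[Si](C)(C)C(C)(C)C)[C@@](C)(O)[C@@H](OC(C)(OC)O3)[C@H]23 | intermediate
24 | C1-acetate of 22 (C2-OH and C3-OH free, acetonide intact) | C=C([C@H](O[Si](C)(C)C(C)(C)C)C[C@@H](OC(C)(C)O1)C1(C)C)[C@H]2C[C@@H](O[Si](C)(C)C(C)(C)C)[C@@](C)(O)[C@@H](O)[C@H]2OC(C)=O | intermediate
25 | C1-acetate with free C2-OH, C3-OH, C10-OH and C11-OH; TBS ethers on O4 and O8 | C=C([C@H](O[Si](C)(C)C(C)(C)C)C[C@@H](O)C(C)(C)O)[C@H]1C[C@@H](O[Si](C)(C)C(C)(C)C)[C@@](C)(O)[C@@H](O)[C@H]1OC(C)=O | intermediate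
26 | angelic acid, (Z)-2-methylbut-2-enoic acid | C/C=C(/C)C(O)=O | starting material
27 | (Z)-2-methylbut-2-enoic 2,4,6-trichlorobenzoic anhydride | C/C=C(/C)C(=O)OC(=O)c1c(Cl)cc(Cl)cc1Cl | intermediate
28 | O2,O10-bis-angelate of 25 (TBS ethers on O4 and O8) | C=C([C@H](O[Si](C)(C)C(C)(C)C)C[C@@H](OC(=O)/C(C)=C\C)C(C)(C)O)[C@H]1C[C@@H](O[Si](C)(C)C(C)(C)C)[C@@](C)(O)[C@@H](OC(=O)/C(C)=C\C)[C@H]1OC(C)=O | intermediate
29 | CNP0325091.1: cyclohexane with C1-OAc, C2-O-angelate, C3-OH, C4-OH and the C6 chain all cis; chain C7(=CH2)–C8(OH)–C9H2–C10(O-angelate)–C11Me2OH; (1S,2S,3R,4R,6R,8R,10R) in the numbering above | C=C([C@H](O)C[C@@H](OC(=O)/C(C)=C\C)C(C)(C)O)[C@H]1C[C@@H](O)[C@@](C)(O)[C@@H](OC(=O)/C(C)=C\C)[C@H]1OC(C)=O | target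

Total step count: 18. Longest linear sequence: 15 steps (5 to 29, steps 4–18); the diene branch (steps 1–3) joins at step 12.

Steps most likely to fail

Step 12. What may go wrong: insufficient or reversed π-facial discrimination (the diene adding to the C6 Si face), or loss of cis-specificity through a stepwise Mukaiyama–Michael course. The fallback uses known chemistry: face control by the intramolecular hydrogen bond of a free α'-hydroxy vinyl ketone, which holds O8 syn to the carbonyl so that the diene adds anti to C9. This needs the C8 epimer, and C8 is inverted afterwards. It sets out from 15. Bu4NF in THF at 0 °C should give the (8R)-hydroxy Weinreb amide F1. A Mitsunobu reaction (4-nitrobenzoic acid, PPh3, DIAD) should give the inverted (8S)-4-nitrobenzoate F2, and K2CO3 in MeOH the (8S)-hydroxy Weinreb amide F3. Vinylmagnesium bromide (3 equiv) should give the (8S)-ketol dienophile F4. F4 and diene 4 in toluene at 0 °C to rt (MgBr2·OEt2 as chelating additive if the rate is low) should give the all-cis adduct with free (8S)-hydroxyl F5, whose ring has the configuration of 18. Cp2TiMe2 should give the (8S)-allylic alcohol F6, a second Mitsunobu reaction the (8R)-4-nitrobenzoate F7, and K2CO3 in MeOH the (8R)-allylic alcohol F8. TBSOTf with 2,6-lutidine returns the route to 19.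

Step 15. What may go wrong: competing osmylation of the exocyclic C7=C14 alkene, or addition anti to O1 on the crowded ring face. The fallback carries out the directed dihydroxylation before the second alkene exists. It sets out from 18. PPTS in MeOH at 0 °C should free O1 to give the C1-hydroxy ketone F9. OsO4/TMEDA at −78 °C with Na2SO3 work-up should give the all-cis triol ketone F10, and MeC(OMe)3 with PPTS the orthoacetate ketone F11. Cp2TiMe2 methylenation then leads to 23, which the aqueous acid of step 16 takes on to 25.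

Step 17. What may go wrong: slow acylation of the hindered C2 and C10 hydroxyls, accompanied by Z to E isomerisation of the angeloyl unit and migration of the C1 acetate to O2. The fallback builds the Z double bonds after acylation. It sets out from 25. Esterification of O2 and O10 with the unhindered 2-[bis(2,2,2-trifluoroethoxy)phosphoryl]propanoic acid (EDC·HCl, DMAP cat., CH2Cl2, 0 °C) should give the bis(phosphonopropionate) F12. Still–Gennari olefination (KN(SiMe3)2, 18-crown-6, THF, −78 °C, acetaldehyde) then forms both Z-trisubstituted enoates and returns the route to 28.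

Further compounds
F1 | step 12 | (2R)-2-hydroxy-N-methoxy-N-methyl-3-[(4R)-2,2,5,5-tetramethyl-1,3-dioxolan-4-yl]propanamide | CON(C)C(=O)[C@H](O)C[C@@H](OC(C)(C)O1)C1(C)C
F2 | step 12 | (2S)-1-[methoxy(methyl)amino]-1-oxo-3-[(4R)-2,2,5,5-tetramethyl-1,3-dioxolan-4-yl]propan-2-yl 4-nitrobenzoate | CON(C)C(=O)[C@@H](OC(=O)c2ccc(cc2)[N+](=O)[O-])C[C@@H](OC(C)(C)O1)C1(C)C
F3 | step 12 | (2S)-2-hydroxy-N-methoxy-N-methyl-3-[(4R)-2,2,5,5-tetramethyl-1,3-dioxolan-4-yl]propanamide | CON(C)C(=O)[C@@H](O)C[C@@H](OC(C)(C)O1)C1(C)C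
F4 | step 12 | (4S)-4-hydroxy-5-[(4R)-2,2,5,5-tetramethyl-1,3-dioxolan-4-yl]pent-1-en-3-one | C=CC(=O)[C@@H](O)C[C@@H](OC(C)(C)O1)C1(C)C
F5 | step 12 | Diels–Alder adduct with free (8S)-hydroxyl: ring as in 18, C8 epimeric and unprotected | O=C([C@@H](O)C[C@@H](OC(C)(C)O1)C1(C)C)[C@H]2C[C@@H](O[Si](C)(C)C(C)(C)C)C(C)=C[C@H]2O[Si](CC)(CC)CC
F6 | step 12 | C7-methylene (8S)-allylic alcohol: F5 with C7=O replaced by C7=CH2 | C=C([C@@H](O)C[C@@H](OC(C)(C)O1)C1(C)C)[C@H]2C[C@@H](O[Si](C)(C)C(C)(C)C)C(C)=C[C@H]2O[Si](CC)(CC)CC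
F7 | step 12 | (8R)-4-nitrobenzoate of the C7-methylene compound (C8 inverted) | C=C([C@H](OC(=O)c3ccc(cc3)[N+](=O)[O-])C[C@@H](OC(C)(C)O1)C1(C)C)[C@H]2C[C@@H](O[Si](C)(C)C(C)(C)C)C(C)=C[C@H]2O[Si](CC)(CC)CC
F8 | step 12 | (8R)-allylic alcohol: 19 lacking the O8 silyl group | C=C([C@H](O)C[C@@H](OC(C)(C)O1)C1(C)C)[C@H]2C[C@@H](O[Si](C)(C)C(C)(C)C)C(C)=C[C@H]2O[Si](CC)(CC)CC
F9 | step 15 | C1-hydroxy ketone: 18 with the triethylsilyl ether cleaved | O=C([C@H](O[Si](C)(C)C(C)(C)C)C[C@@H](OC(C)(C)O1)C1(C)C)[C@H]2C[C@@H](O[Si](C)(C)C(C)(C)C)C(C)=C[C@H]2O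
F10 | step 15 | all-cis C1/C2/C3 triol with C7 ketone | O=C([C@H](O[Si](C)(C)C(C)(C)C)C[C@@H](OC(C)(C)O1)C1(C)C)[C@H]2C[C@@H](O[Si](C)(C)C(C)(C)C)[C@@](C)(O)[C@@H](O)[C@H]2O
F11 | step 15 | cyclic C1,C2-orthoacetate of F10 (C7 ketone) | O=C([C@H](O[Si](C)(C)C(C)(C)C)C[C@@H](OC(C)(C)O1)C1(C)C)[C@H]2C[C@@H](O[Si](C)(C)C(C)(C)C)[C@@](C)(O)[C@@H](OC(C)(OC)O3)[C@H]23
F12 | step 17 | O2,O10-bis{2-[bis(2,2,2-trifluoroethoxy)phosphoryl]propanoate} of 25 | C=C([C@H](O[Si](C)(C)C(C)(C)C)C[C@@H](OC(=O)C(C)P(=O)(OCC(F)(F)F)OCC(F)(F)F)C(C)(C)O)[C@H]1C[C@@H](O[Si](C)(C)C(C)(C)C)[C@@](C)(O)[C@@H](OC(=O)C(C)P(=O)(OCC(F)(F)F)OCC(F)(F)F)[C@H]1OC(C)=O
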